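In a one-step world a flask has a single clock, read off one rate constant; this flask runs through a catalyst, so its clock has to be built.

    starting material + enzyme ⇌ starting complex (K1 = 8.1 /M, k1 = 5900 /M/min)
    second substrate + starting complex ⇌ ternary complex (K2 = 290 /M, k2 = 6500 /M/min)
    ternary complex → enzyme + product (k3 = 22 /min)
    2 starting complex → spent catalyst (k4 = 310 /M/min)
    starting material ⇌ dormant form (K5 = 0.22, k5 = 0.0018 /min)

the same everywhere: starting material 0.050 M; second substrate 0.0475 M; enzyme 5.0 µM
- north-west: time 10 h
- west: time 15 h
- north: time 20 h

1. which of these there is most of at the end, counted by the starting material in it, north-west (product / starting material / ternary complex / starting complex)
2. which of these there is most of at the end, counted by the starting material in it, west (product / starting material / ternary complex / starting complex)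
3. which of these there is most of at the end, counted by the starting material in it, north (product / starting material / ternary complex / starting complex)
4. amount of the one of these that there is most of at the end, in percent of the starting material charged, north-west
5. amount of the one of these that there is most of at the end, in percent of the starting material charged, west
6. amount of the one of these that there is most of at the end, in percent of the starting material charged, north

- percent here means starting material units held: one spent catalyst counts as two
- two of one species on the left: rate k times its square, two consumed each time
- run time (north-west): 10 h

The end state gives the first limit. Each product takes one second substrate, which is the limiting reagent here, so product can reach 95.0% of the starting material charged. The catalyst charge is 0.0100% of that charge, so the complexes cannot compete on this scale, and the contest lies between product and starting material.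

Product forms at 22 /min times [ternary complex]. If the whole catalyst stood as ternary complex, the charge of starting material would turn over in 7.58 h; this time is the turnover clock. Real time per unit of conversion is the clock times the drag, which is catalyst charged over ternary complex. The steady state of both complexes gives drag = 1 + a/[starting material] + b/[second substrate] + c/([starting material][second substrate]). Here a = 3.73 mM is the rate constant of product formation over the rate constant at which starting material binds enzyme, b = 6.83 mM is the loss of ternary complex, both ways, over the rate constant that forms it, and c = 8.44 × 10⁻⁴ M^2 is b over the equilibrium constant of starting complex.

At the charge the drag is 1.57, and it grows as both substrates fall. North-west at 10 h therefore has a ceiling of 83.9%, while west and north keep the stoichiometric ceiling.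

For a floor, the dormant form at its equilibrium share holds 18.0% of the unreacted material, which in this reckoning raises the drag at the charge to 1.67 and stretches the time scale T to 12.6 h. Letting the rate fall with the product of both concentrations gives t/(T + t): 44.2%, 54.3% and 61.3% for north-west, west and north.

Integrating the drag term by term, with the dormant form at that share, tightens this. By this reckoning the fraction 0.5 of the charge stands as product at 8.41 h and the fraction 0.7 at 15.7 h. North-west and west thus lie between these marks, west just below the upper one, and north lies above it.

The forecast, inside this bracket, names product with 57%, 69% and 77% for north-west, west and north, holding that “the enzyme-bound species are negligible on the mass scale”.

The simulation gives 55.6% product and 35.3% starting material in north-west, 68.2% and 25.4% in west, and 75.7% and 19.5% in north.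

In north-west at 10.0 h, ternary complex stands at 24.7% of the catalyst charged, a drag of 4.05 on the clock of 7.58 h. Without the way back from starting complex, north-west reads 83.0% product at that time, and left ten times as long it reads 93.3%, against 55.6%, so part of the shortfall comes from that back step acting together with the reading time. The same flask as west with 1.2 × 10⁻⁵ M of enzyme has a clock of 3.16 h and gives 85.9% product, while with 1.2 × 10⁻⁶ M its clock is 31.6 h, longer than the run, and it gives 25.6%.

The numbers of this flask were drawn at random within sensible limits.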